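(The numbers in the tables are calculated with constants of no real substance, noise included.)

The delta and gamma runs climb in straight lines: from 30.0 s to 90.0 s, delta gains 0.0570 /min and gamma 0.0630 /min, as fractions of the charge of starting material.

| setting | delta | gamma | north-east | south-east |
|---|---|---|---|---|
| starting material | 0.99 M | 0.99 M | 0.99 M | 0.99 M |
| solid reagent | 0.693 M | 0.693 M | 0.693 M | 0.693 M |
| initiator | 20 mM | 29 mM | 39 mM | 39 mM |
| remark | run made earlier | run made earlier |  |  |
| time |  |  | 2.5 min | 10 min |

| run | time / s | product / % |
|---|---|---|
| delta | 10.0 | 1.4 |
| delta | 12.0 | 0.6 |
| delta | 20.0 | 0.7 |
| delta | 30.0 | 2.5 |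
| delta | 50.0 | 4.9 |
| delta | 90.0 | 8.2 |
| gamma | 15.0 | 1.4 |
| gamma | 30.0 | 3.0 |
| gamma | 50.0 | 5.0 |
| gamma | 60.0 | 6.1 |
| gamma | 80.0 | 7.9 |
| gamma | 90.0 | 9.3 |

(readings scatter by 0.5 percentage points)

- percent here means starting material units held: one ended chains B counts as two
- solid reagent is a solid; its amount is given per volume of the solution
- reactions considered so far: 2 first chain carrier -> ended chains B; partner + first chain carrier -> product + second chain carrier; starting material <-> dormant form; solid reagent <-> partner; starting material + second chain carrier -> released group + first chain carrier; starting material + initiating radical -> capped initiator + first chain carrier; initiator -> 2 initiating radical; 2 second chain carrier -> ended chains A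
- at the start none of the solid reagent is in solution

- which one finishes higher in amount of product, in percent of the starting material charged ("neither" within 2 percentage points) (north-east / south-east / neither)
- amount of product at the end, in percent of the starting material charged, north-east
- amount of product at the end, in percent of the starting material charged, south-east

Initiator matters little so far: raising it by a factor of 1.45 moved the slope by a factor of 1.11, and the gap of 0.00600 /min is smaller than the scatter of one slope, 0.00707 /min. Starting material cannot be judged, since both runs hold 0.99 M. Solid reagent, the limiting reagent, enters as a ceiling of 70.0%. On a straight line an error in the slope passes in proportion into the answer, and the times are given.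

The slope is therefore the number to know. The average of both, 0.0600 /min, is the mean product rate, with a scatter of 0.00500 /min. It gives 15.0% for north-east and 60.0% for south-east, the latter uncertain by 5 percentage points and below the ceiling.

The forecast says 15% and 52%, with south-east higher, lower than this reckoning at the longer time, expecting that “the solid shrinks, starting material depletes”. The flasks give 15.3% for north-east and 53.5% for south-east, so south-east finishes higher.

    2 first chain carrier → ended chains B (k = 2.10 × 10⁷ /M/s)
    partner + first chain carrier → product + second chain carrier (k = 4.00 × 10⁵ /M/s)
    starting material ⇌ dormant form (K = 2.90, k = 0.00430 /s)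
    solid reagent ⇌ partner, rate k4*(cs4 - [partner]) while solid is left; crystals form when [partner] > cs4 (solubility = 0.350 M, k = 0.00300 /s)
    starting material + second chain carrier → released group + first chain carrier (k = 76000 /M/s)
    starting material + initiating radical → capped initiator + first chain carrier (k = 2.50 × 10⁶ /M/s)
    initiator → 2 initiating radical (k = 2.30 × 10⁻⁴ /s)
    2 second chain carrier → ended chains A (k = 5.70 × 10⁸ /M/s)

The mean product rate overshoots south-east by 6.5 points, yet it matches the dissolution of partner, 0.0636 /min from the constants, while c partner stands at 0.00493 M after 5.00 min in south-east. The difference in time is the main reason why south-east finishes higher: read at 2.5 min, south-east holds 15.3% instead of 53.5%. Taken as a molar rate, the mean product rate gives 34.9% for the neighbour charged with 1.7 M of starting material, and that flask gives 36.3%.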